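**Strategy.** The tetralin is cut at C4–C4a and C2–C3 (tetralin numbering). C3–C4 is a two-carbon unit wedged between aromatic ring A and the C2 methine, so it is brought in as a vinyl boronate. A palladium-catalysed enantioselective conjunctive cross-coupling joins three simple pieces in one operation: 4-bromoveratrole arylates the vinyl terminus (C4–C4a) while an isopropenyl group shifts from boron to carbon (C2–C3), setting C3; boron there is the placeholder for the C3 methyl. The precursor is an open-chain vinyl(isopropenyl)borate. Ring B is then closed at C1–C8a by acylation, the second aryl is added at C1, and hydrogenation anti to the C3 methyl should set C1 and C2 all-cis.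

Key step: step 1

Remark: atoms are named by the tetralin numbering of the target (C1 aryl-bearing, C2 and C3 methyl-bearing, C4 methylene, ring A the dimethoxybenzo ring, ring B the saturated ring). The MandyPhos ligand is 1,1'-bis[(dimethylamino)(phenyl)methyl]-2,2'-bis[bis(4-methoxy-3,5-dimethylphenyl)phosphino]ferrocene, C64H74FeN2O4P2. Both antipodes are assumed to be commercial, and the one that gives (R)-5 is used.

**Step 1**
Reactants: 1 isopropenylmagnesium bromide; 2 4,4,5,5-tetramethyl-2-vinyl-1,3,2-dioxaborolane (vinylboronic acid pinacol ester); 3 4-bromo-1,2-dimethoxybenzene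
Product: 5 2-[(2R)-1-(3,4-dimethoxyphenyl)-3-methylbut-3-en-2-yl]-4,4,5,5-tetramethyl-1,3,2-dioxaborolane, via vinyl(isopropenyl)borate complex 4 (not isolated)
Conditions: 1, 2, NaOTf, THF, 0 °C to rt; then 3, Pd(OAc)2 (2 mol %), MandyPhos ligand C64H74FeN2O4P2 (2.4 mol %), THF/DMSO, 60 °C
Reagents that add atoms: none
Why: Mechanism: the Grignard reagent adds to boron of 2 to give borate 4; oxidative addition of 3 to zerovalent palladium gives a divalent arylpalladium species that binds the unsubstituted vinyl group of 4, which triggers an anti 1,2-shift of the isopropenyl group from boron to the adjacent carbon (C2–C3) while palladium takes the terminal carbon, and reductive elimination then forms C4–C4a. The closest known reaction type is the enantioselective palladium/MandyPhos conjunctive cross-coupling of Grignard-derived vinylboron ate complexes with aryl halides or triflates, with NaOTf as activator and halide scavenger. No ring is closed in this step. The new C3 stereocentre is set by the chiral bisphosphine, which selects the face of the vinyl group bound to palladium; the ligand antipode is chosen to give (R)-5. The step needs the metallate shift to outrun direct transfer of an alkenyl group to palladium, and activation of the vinyl rather than the isopropenyl group; the first should be secured by the halide-free cationic palladium centre and the bidentate ligand, the second by the much easier binding of the unsubstituted alkene.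

**Step 2**
Reactants: 5
Product: 8 (2R)-2-[(3,4-dimethoxyphenyl)methyl]-3-methylbut-3-en-1-ol, via chloromethyl borate complex 6 (not isolated), via homologated pinacol boronate 7 (not isolated)
Conditions: ClCH2I, n-BuLi, THF, −78 °C to rt; then NaOH, H2O2, 0 °C to rt
Reagents that add atoms: chloroiodomethane, ClCI; hydrogen peroxide, OO; n-butyllithium, [Li]CCCC (lithium counter-ion of 6 only)
Why: Matteson homologation: chloromethyllithium made in the flask adds to boron and the secondary allylic carbon migrates 1,2 with retention as chloride leaves, then the primary C–B bond is oxidised, so the stereocentre keeps its configuration and no new one forms.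

**Step 3**
Reactants: 8
Product: 9 [(2R)-2-[(3,4-dimethoxyphenyl)methyl]-3-methylbut-3-en-1-yl] 4-methylbenzenesulfonate
Conditions: TsCl, pyridine, CH2Cl2, 0 °C to rt
Reagents that add atoms: p-toluenesulfonyl chloride, Cc1ccc(cc1)S(Cl)(=O)=O
Why: Standard sulfonylation (tosylate formation) of an unhindered primary alcohol; the stereocentre is not touched.

**Step 4**
Reactants: 9
Product: 10 4-[(2R)-2,3-dimethylbut-3-en-1-yl]-1,2-dimethoxybenzene
Conditions: LiBHEt3, THF, 0 °C to rt
Reagents that add atoms: none
Why: SN2 hydride displacement of a primary tosylate by LiBHEt3 (reductive deoxygenation) turns the former boron-bearing position into the C3 methyl and leaves the 1,1-disubstituted alkene and the stereocentre alone.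

**Step 5**
Reactants: 10
Product: 12 (3R)-4-(3,4-dimethoxyphenyl)-2,3-dimethylbutan-1-ol (both C2 epimers), via B-alkyl-9-BBN adduct 11 (not isolated)
Conditions: 9-BBN, THF, rt; then NaOH, H2O2, 0 °C to rt
Reagents that add atoms: hydrogen peroxide, OO; 9-borabicyclo[3.3.1]nonane, B1C2CCCC1CCC2 (boron unit of 11 only)
Why: Brown hydroboration–oxidation places boron and then oxygen on the terminal carbon of the 1,1-disubstituted alkene; the new C2 centre forms without control, which is harmless because C2 becomes sp2 in step 8.

**Step 6**
Reactants: 12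
Product: 14 (3R)-4-(3,4-dimethoxyphenyl)-2,3-dimethylbutanoic acid (both C2 epimers), via aldehyde 13 (not isolated)
Conditions: TEMPO (cat.), PhI(OAc)2, MeCN/H2O, rt
Reagents that add atoms: water, O
Why: Oxoammonium (TEMPO/PhI(OAc)2) oxidation of the primary alcohol through aldehyde 13 and its hydrate to the acid is mild enough for the electron-rich ring; C3 is untouched and epimerisation at C2 is irrelevant.

**Step 7**
Reactants: 14
Product: 16 (3R)-6,7-dimethoxy-2,3-dimethyl-3,4-dihydronaphthalen-1(2H)-one (both C2 epimers), via mixed trifluoroacetic anhydride 15 (not isolated)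
Conditions: (CF3CO)2O, CF3CO2H, CH2Cl2, 0 °C to rt
Reagents that add atoms: trifluoroacetic anhydride, O=C(OC(=O)C(F)(F)F)C(F)(F)F (trifluoroacetyl group of 15 only; nothing stays in 16)
Why: Intramolecular Friedel–Crafts acylation through the mixed anhydride closes six-membered ring B (C1–C8a) at the unhindered ring position para to a methoxy group; C3 is β to the new ketone and cannot epimerise.

**Step 8**
Reactants: 16; 3 4-bromo-1,2-dimethoxybenzene
Product: 19 (2R)-4-(3,4-dimethoxyphenyl)-6,7-dimethoxy-2,3-dimethyl-1,2-dihydronaphthalene, via 3,4-dimethoxyphenyllithium 17 (not isolated), via tertiary dibenzylic carbinol 18 (not isolated)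
Conditions: 3, n-BuLi, THF, −78 °C; then 16, −78 to 0 °C; H2O; then TsOH·H2O (cat.), toluene, 50 °C
Reagents that add atoms: n-butyllithium, [Li]CCCC (lithium of 17 only; no reagent atom stays in 19)
Why: 1,2-Addition of the aryllithium (bromine–lithium exchange on 3) to the ketone, then acid-catalysed E1 dehydration of the tertiary carbinol, which can lose only the C2 hydrogen and so gives the conjugated tetrasubstituted alkene; C1 and C2 become sp2 and C3 stays R.

**Step 9**
Reactants: 19
Product: 20 (1S,2R,3R)-1-(3,4-dimethoxyphenyl)-6,7-dimethoxy-2,3-dimethyl-1,2,3,4-tetrahydronaphthalene (target)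
Conditions: H2 (4 atm), Pd/C (10 %), EtOAc, rt
Reagents that add atoms: none
Why: Heterogeneous syn-hydrogenation: the C3 methyl should sit pseudoaxial to avoid A(1,2) strain with the C2 methyl and block one face, so both hydrogens should add from the other face and place the C1 aryl and the C2 methyl cis to the C3 methyl, which is the (1S,2R,3R) all-cis isomer.

**Compound list**
1 | isopropenylmagnesium bromide | CC(=C)[Mg]Br | starting material
2 | 4,4,5,5-tetramethyl-2-vinyl-1,3,2-dioxaborolane | C=CB1OC(C)(C)C(C)(C)O1 | starting material
3 | 4-bromo-1,2-dimethoxybenzene | COc1ccc(Br)cc1OC | starting material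
4 | bromomagnesium isopropenyl(vinyl)(pinacolato)borate | C=C[B-]1(C(C)=C)OC(C)(C)C(C)(C)O1.[Mg+]Br | intermediate (not isolated)
5 | 2-[(2R)-1-(3,4-dimethoxyphenyl)-3-methylbut-3-en-2-yl]-4,4,5,5-tetramethyl-1,3,2-dioxaborolane | COc1ccc(C[C@@H](B2OC(C)(C)C(C)(C)O2)C(C)=C)cc1OC | intermediate
6 | lithium (chloromethyl) borate complex of 5 | COc1ccc(C[C@@H]([B-]2(CCl)OC(C)(C)C(C)(C)O2)C(C)=C)cc1OC.[Li+] | intermediate (not isolated)
7 | 2-[(2R)-2-[(3,4-dimethoxyphenyl)methyl]-3-methylbut-3-en-1-yl]-4,4,5,5-tetramethyl-1,3,2-dioxaborolane | COc1ccc(C[C@@H](CB2OC(C)(C)C(C)(C)O2)C(C)=C)cc1OC | intermediate (not isolated)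
8 | (2R)-2-[(3,4-dimethoxyphenyl)methyl]-3-methylbut-3-en-1-ol | COc1ccc(C[C@@H](CO)C(C)=C)cc1OC | intermediate
9 | [(2R)-2-[(3,4-dimethoxyphenyl)methyl]-3-methylbut-3-en-1-yl] 4-methylbenzenesulfonate | COc1ccc(C[C@@H](COS(=O)(=O)c2ccc(C)cc2)C(C)=C)cc1OC | intermediate
10 | 4-[(2R)-2,3-dimethylbut-3-en-1-yl]-1,2-dimethoxybenzene | COc1ccc(C[C@@H](C)C(C)=C)cc1OC | intermediate
11 | 9-[(3R)-4-(3,4-dimethoxyphenyl)-2,3-dimethylbutyl]-9-borabicyclo[3.3.1]nonane (C2 epimers) | COc1ccc(C[C@@H](C)C(C)CB2C3CCCC2CCC3)cc1OC | intermediate (not isolated)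
12 | (3R)-4-(3,4-dimethoxyphenyl)-2,3-dimethylbutan-1-ol (C2 epimers) | COc1ccc(C[C@@H](C)C(C)CO)cc1OC | intermediate
13 | (3R)-4-(3,4-dimethoxyphenyl)-2,3-dimethylbutanal (C2 epimers) | COc1ccc(C[C@@H](C)C(C)C=O)cc1OC | intermediate (not isolated)
14 | (3R)-4-(3,4-dimethoxyphenyl)-2,3-dimethylbutanoic acid (C2 epimers) | COc1ccc(C[C@@H](C)C(C)C(O)=O)cc1OC | intermediate
15 | (3R)-4-(3,4-dimethoxyphenyl)-2,3-dimethylbutanoic trifluoroacetic anhydride (C2 epimers) | COc1ccc(C[C@@H](C)C(C)C(=O)OC(=O)C(F)(F)F)cc1OC | intermediate (not isolated)
16 | (3R)-6,7-dimethoxy-2,3-dimethyl-3,4-dihydronaphthalen-1(2H)-one (C2 epimers) | COc1cc2C[C@@H](C)C(C)C(=O)c2cc1OC | intermediate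
17 | 3,4-dimethoxyphenyllithium | COc1ccc([Li])cc1OC | intermediate (not isolated)
18 | (3R)-1-(3,4-dimethoxyphenyl)-6,7-dimethoxy-2,3-dimethyl-1,2,3,4-tetrahydronaphthalen-1-ol (C1/C2 isomers) | COc1ccc(C2(O)C(C)[C@H](C)Cc3cc(OC)c(OC)cc23)cc1OC | intermediate (not isolated)
19 | (2R)-4-(3,4-dimethoxyphenyl)-6,7-dimethoxy-2,3-dimethyl-1,2-dihydronaphthalene | COc1ccc(C2=C(C)[C@H](C)Cc3cc(OC)c(OC)cc23)cc1OC | intermediate
20 | (1S,2R,3R)-1-(3,4-dimethoxyphenyl)-6,7-dimethoxy-2,3-dimethyl-1,2,3,4-tetrahydronaphthalene | COc1ccc([C@H]2c3cc(OC)c(OC)cc3C[C@@H](C)[C@H]2C)cc1OC | target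

**Total step count:** 9. **Longest linear sequence:** 9 steps (1, 2 and 3 to 20).

**Steps most likely to fail**

1. Step 1. An alkenyl group may pass directly from boron to palladium (simple cross-coupling), palladium may activate the isopropenyl instead of the vinyl group, or the enantioselectivity may erode with the alkenyl migrating group. The fallback sets out from 3 and comes back at 5, and moves the control of C3 from the palladium catalyst to a sparteine-mediated deprotonation (lithiation–borylation). Bromine–lithium exchange on 3 gives 17, which opens ethylene oxide to give 2-(3,4-dimethoxyphenyl)ethanol F1. N,N-Diisopropylcarbamoyl chloride and Et3N give 2-(3,4-dimethoxyphenyl)ethyl N,N-diisopropylcarbamate F2. Treatment with s-BuLi/(−)-sparteine in Et2O at −78 °C should remove the pro-S hydrogen to give the (S)-lithiated carbamate F3. Isopropenylboronic acid pinacol ester should add with retention to give the lithium boronate complex F4. Warming with MgBr2·OEt2 should induce the 1,2-shift of the isopropenyl group with inversion and loss of the carbamate, giving (R)-5.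

2. Step 9. Uptake at the tetrasubstituted double bond may be slow on the metal surface, the double bond may migrate, or the C3 methyl may discriminate the two faces too weakly. The fallback sets out from 19 and comes back at 20 and makes no new compound (F0). It moves stereocontrol from the substrate to the catalyst: homogeneous hydrogenation with the cationic iridium complex [Ir(cod)(t-Bu-PHOX)][B(3,5-(CF3)2C6H3)4] (cod = cycloocta-1,5-diene, t-Bu-PHOX = C25H26NOP) under H2 (50 bar) in CH2Cl2. The ligand antipode is chosen so that catalyst and substrate bias both deliver hydrogen anti to the C3 methyl.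

3. Step 8. The basic aryllithium may enolise the α-branched, electron-rich ketone instead of adding to it, and the acid may shift the new double bond during dehydration. The fallback sets out from 16 and comes back at 19, and brings the aryl group in by cross-coupling instead of carbonyl addition. KN(SiMe3)2 and PhNTf2 (THF, −78 °C) should convert 16 into (3R)-6,7-dimethoxy-2,3-dimethyl-3,4-dihydronaphthalen-1-yl trifluoromethanesulfonate F5. Suzuki–Miyaura coupling with 3,4-dimethoxyphenylboronic acid (Pd(PPh3)4, K2CO3, dioxane/H2O, 80 °C) should then give 19 without any acid step.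

**Further compounds**
F1 | step 1 | 2-(3,4-dimethoxyphenyl)ethanol | COc1ccc(CCO)cc1OC
F2 | step 1 | 2-(3,4-dimethoxyphenyl)ethyl N,N-diisopropylcarbamate | COc1ccc(CCOC(=O)N(C(C)C)C(C)C)cc1OC
F3 | step 1 | (1S)-2-(3,4-dimethoxyphenyl)-1-lithioethyl N,N-diisopropylcarbamate | COc1ccc(C[C@H]([Li])OC(=O)N(C(C)C)C(C)C)cc1OC
F4 | step 1 | lithium boronate complex of F3 with isopropenylboronic acid pinacol ester | COc1ccc(C[C@H]([B-]2(C(C)=C)OC(C)(C)C(C)(C)O2)OC(=O)N(C(C)C)C(C)C)cc1OC.[Li+]
F0 | step 9 | none | none
F5 | step 8 | (3R)-6,7-dimethoxy-2,3-dimethyl-3,4-dihydronaphthalen-1-yl trifluoromethanesulfonate | COc1cc2C[C@@H](C)C(C)=C(OS(=O)(=O)C(F)(F)F)c2cc1OC
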